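The synthesis rests on cutting the sp2–sp2 bond between the β-carbon of the acrylate ester and C5, the substituted olefinic carbon of the bicyclo[2.2.2]octene ring. One Mizoroki–Heck reaction forms this bond, sets the (E)-dienoate and unites two complete, enantiopure halves. It exploits the position of C5 next to bridgehead C4. An alkenyl bromide there, inherited from C4 of a 4-bromophenol, can neither eliminate nor isomerise (Bredt). The precursor is a tricyclic bromo lactone ketal in which the C8 carboxyl group and the C3 ketone mask each other. It comes from a dearomatisation/intramolecular Diels–Alder cascade whose five stereocentres are relayed from one bought, later discarded, benzylic stereocentre.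

Key step: step 7

Numbering of the cage used throughout (bicyclo[2.2.2]octene):
- C1 is the bridgehead between C2 (ketone), C6 and C7.
- C3 is the second carbon of the oxygenated bridge.
- C4 is the bridgehead between C3, C5 and C8.
- C5=C6 is the ring olefin; C5 bears Br or the side chain.
- C7 bears the aryl group.
- C8 bears the carboxyl carbon.

Assumption: in step 4 the carboxylate is taken to attack the alkoxy-bearing ring carbon from the face turned away from the phenyl group of the 1-phenylethyl ether. The enantiomer of 1-phenylethanol that gives the 3R cage is used in step 1.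

Step 1
Reactants: 1 4-bromo-2-hydroxybenzaldehyde; 2 1-phenylethanol (the enantiomer that leads to (3R)-12)
Product: 3 4-bromo-2-(1-phenylethoxy)benzaldehyde
Conditions: PPh3, DIAD, toluene, 0 °C to rt
Reagents that add atoms: none
Why: Mitsunobu etherification of the acidic salicylaldehyde OH displaces the activated benzylic alcohol by SN2, so the bought centre is inverted to give the ether that later acts as a removable controller.

Step 2
Reactants: 3 4-bromo-2-(1-phenylethoxy)benzaldehyde
Product: 5 4-bromo-2-(1-phenylethoxy)phenol, via aryl formate 4 (not isolated)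
Conditions: mCPBA, CH2Cl2, 0 °C to rt; then K2CO3 (cat.), MeOH, rt
Reagents that add atoms: mCPBA, O=C(OO)c1cccc(Cl)c1
Why: In this Baeyer–Villiger (Dakin-type) oxidation the ortho-alkoxyaryl group migrates in preference to hydrogen and methanolysis of the formate frees the phenol, which fixes the OH/OR/Br pattern without a regiochemical question and leaves the stereocentre untouched.

Step 3
Reactants: 6 3,4-bis(benzyloxy)benzaldehyde; 7 malonic acid
Product: 9 (E)-3-[3,4-bis(benzyloxy)phenyl]acrylic acid, via arylidenemalonic acid 8 (not isolated)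
Conditions: pyridine, piperidine (cat.), 90 °C
Reagents that add atoms: none
Why: Knoevenagel–Doebner condensation with decarboxylation in the flask should give the thermodynamically preferred (E)-cinnamic acid.

Step 4
Reactants: 5 4-bromo-2-(1-phenylethoxy)phenol; 9 (E)-3-[3,4-bis(benzyloxy)phenyl]acrylic acid
Product: 12 tricyclic bromo lactone ketal (1S,3R,4S,7S,8R), via bis(acyloxy)iodobenzene 10 (not isolated), via bromodienone 11 (not isolated)
Conditions: 9 (2.1 equiv), PhI(OAc)2, PhCl, 50 °C, reduced pressure (AcOH off); then 5, CH2Cl2, −20 to 0 °C; then toluene (0.01 M), BHT, 100 °C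
Reagents that add atoms: none
Why: This is a Wessely-type oxidative dearomatisation with a trivalent iodine dicarboxylate followed by a type 1 intramolecular Diels–Alder reaction: the carboxylate adds to the alkoxy-bearing ortho carbon (para position blocked by Br, which also slows dienone dimerisation) from the face flanked by methyl rather than phenyl of the ether held in its conformer of least A1,3 strain, which sets C3, and the three-atom ester tether then lets the (E)-alkene reach only the acyloxy-bearing face, closes the γ-lactone, bonds its α-carbon to the diene terminus next to C3 and so relays C1, C4, C7 and C8 (carbonyl syn to the C2–C3 bridge, aryl trans to it and syn to C5=C6), while any minor C3 epimer ends as a diastereomer removable by chromatography.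

Step 5
Reactants: 13 sodium (R)-3-(3,4-dihydroxyphenyl)-2-hydroxypropanoate (sodium danshensu)
Product: 14 benzyl (R)-3-[3,4-bis(benzyloxy)phenyl]-2-hydroxypropanoate
Conditions: BnBr (3.3 equiv), K2CO3, DMF, argon, rt
Reagents that add atoms: benzyl bromide, BrCc1ccccc1
Why: Williamson-type O-alkylation takes the carboxylate and the two phenoxides but not the much less acidic secondary alcohol, and the bought (R) centre is not involved.

Step 6
Reactants: 14 benzyl (R)-3-[3,4-bis(benzyloxy)phenyl]-2-hydroxypropanoate
Product: 15 benzyl (R)-2-(acryloyloxy)-3-[3,4-bis(benzyloxy)phenyl]propanoate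
Conditions: acryloyl chloride, Et3N, CH2Cl2, −20 to 0 °C
Reagents that add atoms: acryloyl chloride, C=CC(=O)Cl
Why: Simple O-acylation of the only free hydroxyl group at low temperature leaves the C–O bond and hence the (R) configuration intact.

Step 7
Reactants: 12 tricyclic bromo lactone ketal; 15 benzyl (R)-2-(acryloyloxy)-3-[3,4-bis(benzyloxy)phenyl]propanoate
Product: 16 fully protected yunnaneic acid C (cage 1R,3R,4R,7S,8R; side chain E and R)
Conditions: Pd2(dba)3 (2.5 mol %), [(t-Bu)3PH]BF4 (10 mol %), Cy2NMe, BHT, 1,4-dioxane, 50 °C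
Reagents that add atoms: none
Why: Zerovalent palladium inserts into the only C–Br bond of 12, the alkenylpalladium adds syn across the acrylate C=C of 15 with carbon–carbon bond formation at the unsubstituted β-carbon, and syn β-hydride elimination releases the dienoate, that is a Mizoroki–Heck reaction of an alkenyl bromide with an acrylate, a well-known route to 2,4-dienoates. No ring is closed and no stereocentre is created; the only new stereoelement, the (E) double bond, follows from the syn-insertion/syn-elimination sequence with ester and cage anti. Regioselectivity rests on the polarised, terminally unhindered acrylate, and site selectivity on the bromine that marks C5 rather than C6 of the ring olefin. The cage protects itself: both positions allylic to C5=C6 are bridgeheads, so hydride elimination or double-bond migration into the ring is forbidden by Bredt's rule, the C1–H next to the ketone cannot enolise, and the lactone C–O bond at quaternary C3 is only homoallylic and should not be ionised by zerovalent palladium. The hindered amine and the low temperature allowed by P(t-Bu)3 should spare the α-acyloxy ester stereocentre of 15. Because 15 is enantiopure, any trace of the antipodal cage becomes a diastereomer that can be removed here.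

Step 8
Reactants: 16 fully protected yunnaneic acid C
Product: 18 yunnaneic acid C, via hydroxy lactone 17 (not isolated)
Conditions: BCl3 (15 equiv), C6HMe5 (20 equiv), CH2Cl2, −78 to −30 °C; then THF/H2O, 0 °C
Reagents that add atoms: none
Why: In this Lewis-acid debenzylation with a non-basic cation scavenger, BCl3 cleaves the four aryl benzyl ethers, the benzyl ester and, fastest, the secondary benzylic O–C bond of the ketal on the side of the protecting group (so C3 itself never ionises), pentamethylbenzene traps the benzylic cations by Friedel–Crafts alkylation, and after hydrolysis of the borates hemiketal 17 opens to the C3 ketone and the C8 carboxylic acid without touching a stereocentre or either C=C bond.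

Compound list
1 | 4-bromo-2-hydroxybenzaldehyde | O=Cc1ccc(Br)cc1O | starting material
2 | 1-phenylethanol (one enantiomer; its configuration and that of the derived 1-phenylethoxy groups are not encoded in the SMILES) | CC(O)c1ccccc1 | starting material
3 | 4-bromo-2-(1-phenylethoxy)benzaldehyde | O=Cc1ccc(Br)cc1OC(C)c1ccccc1 | intermediate
4 | 4-bromo-2-(1-phenylethoxy)phenyl formate | O=COc1ccc(Br)cc1OC(C)c1ccccc1 | intermediate
5 | 4-bromo-2-(1-phenylethoxy)phenol | Oc1ccc(Br)cc1OC(C)c1ccccc1 | intermediate
6 | 3,4-bis(benzyloxy)benzaldehyde | O=Cc1ccc(OCc2ccccc2)c(OCc2ccccc2)c1 | starting material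
7 | malonic acid | OC(=O)CC(=O)O | starting material
8 | 2-[3,4-bis(benzyloxy)benzylidene]malonic acid | OC(=O)C(=Cc1ccc(OCc2ccccc2)c(OCc2ccccc2)c1)C(=O)O | intermediate
9 | (E)-3-[3,4-bis(benzyloxy)phenyl]acrylic acid | OC(=O)/C=C/c1ccc(OCc2ccccc2)c(OCc2ccccc2)c1 | intermediate
10 | phenyliodine bis{(E)-3-[3,4-bis(benzyloxy)phenyl]acrylate} | O=C(/C=C/c1ccc(OCc2ccccc2)c(OCc2ccccc2)c1)OI(OC(=O)/C=C/c1ccc(OCc2ccccc2)c(OCc2ccccc2)c1)c1ccccc1 | intermediate
11 | (1R)-3-bromo-6-oxo-1-(1-phenylethoxy)cyclohexa-2,4-dien-1-yl (E)-3-[3,4-bis(benzyloxy)phenyl]acrylate | O=C1C=CC(Br)=C[C@@]1(OC(C)c1ccccc1)OC(=O)/C=C/c1ccc(OCc2ccccc2)c(OCc2ccccc2)c1 | intermediate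
12 | (1S,3R,4S,7S,8R)-7-[3,4-bis(benzyloxy)phenyl]-5-bromo-2-oxo-3-(1-phenylethoxy)bicyclo[2.2.2]oct-5-ene-8-carboxylic acid closed as γ-lactone onto the second oxygen at C3 (lactone carbonyl syn to the C2–C3 bridge, aryl syn to C5=C6) | BrC1=C[C@H]2C(=O)[C@@]3(OC(C)c4ccccc4)[C@@H]1[C@H](C(=O)O3)[C@H]2c1ccc(OCc2ccccc2)c(OCc2ccccc2)c1 | intermediate
13 | sodium (R)-3-(3,4-dihydroxyphenyl)-2-hydroxypropanoate | [Na+].[O-]C(=O)[C@H](O)Cc1ccc(O)c(O)c1 | starting material
14 | benzyl (R)-3-[3,4-bis(benzyloxy)phenyl]-2-hydroxypropanoate | O=C(OCc1ccccc1)[C@H](O)Cc1ccc(OCc2ccccc2)c(OCc2ccccc2)c1 | intermediate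
15 | benzyl (R)-2-(acryloyloxy)-3-[3,4-bis(benzyloxy)phenyl]propanoate | C=CC(=O)O[C@H](Cc1ccc(OCc2ccccc2)c(OCc2ccccc2)c1)C(=O)OCc1ccccc1 | intermediate
16 | benzyl (2R)-3-[3,4-bis(benzyloxy)phenyl]-2-{[(2E)-3-(cage-C5-yl)prop-2-enoyl]oxy}propanoate, the cage being the lactone ketal of 12 with the side chain in place of Br (1R,3R,4R,7S,8R) | O=C(/C=C/C1=C[C@H]2C(=O)[C@@]3(OC(C)c4ccccc4)[C@@H]1[C@H](C(=O)O3)[C@H]2c1ccc(OCc2ccccc2)c(OCc2ccccc2)c1)O[C@H](Cc1ccc(OCc2ccccc2)c(OCc2ccccc2)c1)C(=O)OCc1ccccc1 | intermediate
17 | hydroxy lactone (ring tautomer of the target: C3 carries OH and the lactone oxygen, 3R) | O=C(/C=C/C1=C[C@H]2C(=O)[C@@]3(O)[C@@H]1[C@H](C(=O)O3)[C@H]2c1ccc(O)c(O)c1)O[C@H](Cc1ccc(O)c(O)c1)C(=O)O | intermediate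
18 | yunnaneic acid C, (1R,4R,7S,8R)-5-[(1E)-3-{[(1R)-1-carboxy-2-(3,4-dihydroxyphenyl)ethyl]oxy}-3-oxoprop-1-en-1-yl]-7-(3,4-dihydroxyphenyl)-2,3-dioxobicyclo[2.2.2]oct-5-ene-8-carboxylic acid | O=C(/C=C/C1=C[C@H]2C(=O)C(=O)[C@@H]1[C@H](C(=O)O)[C@H]2c1ccc(O)c(O)c1)O[C@H](Cc1ccc(O)c(O)c1)C(=O)O | target

Total step count: 8. Longest linear sequence: 5 (steps 1, 2, 4, 7, 8).

Steps most likely to fail

**Step 4.**
- What may go wrong: little facial discrimination when the carboxylate attacks the alkoxy-bearing carbon, sluggish acyloxylation next to the secondary ether, or hydrolysis of the dienone before it cyclises.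
- Fallback: stereocontrol by late resolution instead of an auxiliary. It sets out from acid 9 and comes back at 18. 2-(Benzyloxy)phenol is brominated para to the hydroxyl group (NBS, MeCN, 0 °C) to 2-(benzyloxy)-4-bromophenol F1. Oxidation with iodane 10 as in step 4 gives the racemic benzyloxy dienone F2, which cyclises in hot toluene to the racemic benzyloxy lactone ketal F3. Heck coupling with enantiopure 15 as in step 7 turns the racemate into two diastereomers, the wanted coupled ester F4 and the cage-antipodal coupled ester F5, which are separated by chromatography. BCl3/C6HMe5 as in step 8 converts F4 through 17 into 18.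

**Step 7.**
- What may go wrong: slow oxidative addition at the bromide crowded by the neighbouring 1-phenylethoxy group, polymerisation of the acrylate, or base-induced epimerisation of the α-acyloxy ester.
- Fallback: a base-free Stille coupling with reversed choice of the activated partner. It sets out from alcohol 14 and bromide 12 and comes back at 16. 14 is esterified with (E)-3-(tributylstannyl)acrylic acid (DCC, DMAP, CH2Cl2, 0 °C) to the β-stannylacrylate F6. Pd2(dba)3, AsPh3, CuI, NMP, rt to 40 °C then joins F6 and 12 at the same two carbons with retention of the (E) geometry to give 16.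

**Step 8.**
- What may go wrong: incomplete cleavage of the benzyl ester, C-benzylation of the liberated catechols, or Lewis-acid activation of the unveiled diketone with participation of the ring olefin or the carboxyl group.
- Fallback: a protecting set that falls to a Brønsted acid. It sets out from phenol 5 and comes back at 18. 5-Bromo-2,2-dimethyl-1,3-benzodioxole and acrylic acid (Pd(OAc)2, P(o-tol)3, Et3N, 90 °C) give the acetonide cinnamic acid F7. Treatment as in step 4 leads through the acetonide iodane F8 and the acetonide dienone F9 to the acetonide bromo lactone ketal F10. The Grignard reagent of the same aryl bromide opens tert-butyl (R)-oxirane-2-carboxylate at its CH2 group (CuI cat., THF, −40 °C) to the tert-butyl hydroxy ester F11. Acryloyl chloride/Et3N gives the tert-butyl acrylate F12. Coupling as in step 7 gives the acid-labile coupled ester F13. TFA/H2O (9:1), rt, removes both acetonides, the tert-butyl ester and the benzylic ketal ether, and 17 opens to 18.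

Further compounds
F1 | step 4 | 2-(benzyloxy)-4-bromophenol | Oc1ccc(Br)cc1OCc1ccccc1
F2 | step 4 | racemic 1-(benzyloxy)-3-bromo-6-oxocyclohexa-2,4-dien-1-yl (E)-3-[3,4-bis(benzyloxy)phenyl]acrylate | O=C1C=CC(Br)=CC1(OCc1ccccc1)OC(=O)/C=C/c1ccc(OCc2ccccc2)c(OCc2ccccc2)c1
F3 | step 4 | racemic benzyloxy lactone ketal (analogue of 12 with OBn at C3; the enantiomer that leads on is drawn) | BrC1=C[C@H]2C(=O)[C@@]3(OCc4ccccc4)[C@@H]1[C@H](C(=O)O3)[C@H]2c1ccc(OCc2ccccc2)c(OCc2ccccc2)c1
F4 | step 4 | wanted coupled ester (analogue of 16 with OBn at C3) | O=C(/C=C/C1=C[C@H]2C(=O)[C@@]3(OCc4ccccc4)[C@@H]1[C@H](C(=O)O3)[C@H]2c1ccc(OCc2ccccc2)c(OCc2ccccc2)c1)O[C@H](Cc1ccc(OCc2ccccc2)c(OCc2ccccc2)c1)C(=O)OCc1ccccc1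
F5 | step 4 | cage-antipodal coupled ester (diastereomer of F4) | O=C(/C=C/C1=C[C@@H]2C(=O)[C@]3(OCc4ccccc4)[C@H]1[C@@H](C(=O)O3)[C@@H]2c1ccc(OCc2ccccc2)c(OCc2ccccc2)c1)O[C@H](Cc1ccc(OCc2ccccc2)c(OCc2ccccc2)c1)C(=O)OCc1ccccc1
F6 | step 7 | benzyl (R)-3-[3,4-bis(benzyloxy)phenyl]-2-{[(E)-3-(tributylstannyl)acryloyl]oxy}propanoate | CCCC[Sn](CCCC)(CCCC)/C=C/C(=O)O[C@H](Cc1ccc(OCc2ccccc2)c(OCc2ccccc2)c1)C(=O)OCc1ccccc1
F7 | step 8 | (E)-3-(2,2-dimethyl-1,3-benzodioxol-5-yl)acrylic acid | OC(=O)/C=C/c1ccc2OC(C)(C)Oc2c1
F8 | step 8 | phenyliodine bis[(E)-3-(2,2-dimethyl-1,3-benzodioxol-5-yl)acrylate] | O=C(/C=C/c1ccc2OC(C)(C)Oc2c1)OI(OC(=O)/C=C/c1ccc2OC(C)(C)Oc2c1)c1ccccc1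
F9 | step 8 | (1R)-3-bromo-6-oxo-1-(1-phenylethoxy)cyclohexa-2,4-dien-1-yl (E)-3-(2,2-dimethyl-1,3-benzodioxol-5-yl)acrylate | O=C1C=CC(Br)=C[C@@]1(OC(C)c1ccccc1)OC(=O)/C=C/c1ccc2OC(C)(C)Oc2c1
F10 | step 8 | acetonide bromo lactone ketal (analogue of 12) | BrC1=C[C@H]2C(=O)[C@@]3(OC(C)c4ccccc4)[C@@H]1[C@H](C(=O)O3)[C@H]2c1ccc2OC(C)(C)Oc2c1
F11 | step 8 | tert-butyl (R)-3-(2,2-dimethyl-1,3-benzodioxol-5-yl)-2-hydroxypropanoate | CC(C)(C)OC(=O)[C@H](O)Cc1ccc2OC(C)(C)Oc2c1
F12 | step 8 | tert-butyl (R)-2-(acryloyloxy)-3-(2,2-dimethyl-1,3-benzodioxol-5-yl)propanoate | C=CC(=O)O[C@H](Cc1ccc2OC(C)(C)Oc2c1)C(=O)OC(C)(C)C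
F13 | step 8 | acid-labile coupled ester (analogue of 16) | O=C(/C=C/C1=C[C@H]2C(=O)[C@@]3(OC(C)c4ccccc4)[C@@H]1[C@H](C(=O)O3)[C@H]2c1ccc2OC(C)(C)Oc2c1)O[C@H](Cc1ccc2OC(C)(C)Oc2c1)C(=O)OC(C)(C)C
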